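Ring A, the ten-membered carbocycle, is closed at C9–C10 (germacranolide numbering: lactone C12–O–C6, ester oxygen on C8) by a nickel-catalysed reductive coupling of two carbon–halogen bonds of one chain. The step exploits the homoallylic alcohol unit C8(OH)–C9H2–C10(Me)=C1 that flanks the butenolide (ring B): C9 is carried as the primary halide of an enantiopure halohydrin, C10 as an (E)-alkenyl bromide. In one operation it forms ring A, transfers the alkene geometry and leaves C8–OH free for the methacrylate. Its precursor is an open-chain butenolide bromohydrin; C6 and C8 come from two catalyst-controlled steps before it.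

Key step: step 12

Remarks on the chemistry:
- Atom labels follow germacranolide numbering: C1=C10 (C14 methyl), C2 ketone, C3, C4=C5 (C15 methyl), C6 lactone carbinol, C7=C11 butenolide alkene, C8 ester carbinol, C9, C12 lactone carbonyl, C13 acetoxymethyl carbon. TBS = tert-butyldimethylsilyl, TES = triethylsilyl.
- The C2 carbinol of the intermediates is oxidised in step 16. Its configuration is fixed (as drawn) only so that every intermediate is a single isomer; either antipode would serve.
- The sense of induction in steps 2, 7 and 10 is assumed from the accepted models for these catalysts; the antipodal catalyst would be used if the sense proved opposite.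

Step 1
Reactants: 1 methyl 3-methylbut-2-enoate
Product: 2 tert-butyl{[(1Z)-1-methoxy-3-methylbuta-1,3-dien-1-yl]oxy}dimethylsilane
Conditions: LDA, THF/DMPU, −78 °C; TBSCl
Reagents that add atoms: tert-butyldimethylsilyl chloride, CC(C)(C)[Si](C)(C)Cl
Why: γ-Deprotonation of the enoate and O-silylation of the extended enolate (silyl dienol ether formation) should give the dienolate needed for a vinylogous aldol; no stereocentre is formed and the ketene acetal geometry is of no consequence.

Step 2
Reactants: 2 silyl dienol ether; 3 but-2-ynal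
Product: 4 methyl (2E,5S)-5-hydroxy-3-methyloct-2-en-6-ynoate
Conditions: SiCl4, chiral binaphthyldiamine-derived bisphosphoramide (5 mol%), i-Pr2NEt (cat.), CH2Cl2, −78 °C; aq. NaHCO3
Reagents that add atoms: none
Why: Lewis-base-catalysed vinylogous Mukaiyama aldol reaction in which the dienolate attacks through its γ-carbon to give the (E)-enoate, and the chiral phosphoramide-bound silicon cation selects one aldehyde face to set the carbinol (C2).

Step 3
Reactants: 4 hydroxy enynoate
Product: 5 methyl (2E,5S)-5-(tert-butyldimethylsilyloxy)-3-methyloct-2-en-6-ynoate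
Conditions: TBSCl, imidazole, DMF, rt
Reagents that add atoms: tert-butyldimethylsilyl chloride, CC(C)(C)[Si](C)(C)Cl
Why: Standard silyl ether formation protects the C2 hydroxyl until the last step; the stereocentre is untouched.

Step 4
Reactants: 5 silyl ether
Product: 7 methyl (2E,5S,6E)-7-bromo-5-(tert-butyldimethylsilyloxy)-3-methylocta-2,6-dienoate, via alkenylzirconocene chloride 6 (not isolated)
Conditions: Cp2Zr(H)Cl (2 equiv), THF, rt to 45 °C; then NBS, 0 °C
Reagents that add atoms: zirconocene hydrochloride, [H][Zr](Cl)(C1C=CC=C1)C1C=CC=C1 (zirconium only in 6); N-bromosuccinimide, BrN1C(=O)CCC1=O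
Why: Hydrozirconation adds Zr–H syn across the 2-alkyne, with zirconium settling on the less hindered methyl-bearing carbon after equilibration, and bromodezirconation with retention should give the (E)-2-bromoalkene (the future C1=C10 with C10–Br); the ester is tolerated at this temperature.

Step 5
Reactants: 7 bromo dienoate
Product: 8 (2E,5S,6E)-7-bromo-5-(tert-butyldimethylsilyloxy)-3-methylocta-2,6-dien-1-ol
Conditions: i-Bu2AlH (2.2 equiv), CH2Cl2, −78 °C
Reagents that add atoms: none
Why: 1,2-Reduction of the enoate by the aluminium hydride gives the allylic alcohol without touching the alkenyl bromide or the silyl ether.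

Step 6
Reactants: 8 allylic alcohol
Product: 9 (2E,5S,6E)-7-bromo-5-(tert-butyldimethylsilyloxy)-3-methylocta-2,6-dienal
Conditions: MnO2, CH2Cl2, rt
Reagents that add atoms: none
Why: Allylic oxidation with manganese dioxide gives the enal (C6 aldehyde) with the (E) geometry of C4=C5 retained.

Step 7
Reactants: 9 enal; 10 methyl propiolate
Product: 11 methyl (4R,5E,8S,9E)-10-bromo-8-(tert-butyldimethylsilyloxy)-4-hydroxy-6-methylundeca-5,9-dien-2-ynoate
Conditions: (S,S)-ProPhenol (20 mol%), Me2Zn (3 equiv), Ph3PO (40 mol%), toluene, 4 °C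
Reagents that add atoms: none
Why: Zinc–ProPhenol-catalysed enantioselective alkynylation of an enal, in which the dinuclear zinc catalyst delivers the zinc acetylide of the propiolate to one face of the aldehyde and so sets C6 (4R here) under catalyst control.

Step 8
Reactants: 11 γ-hydroxy ynoate; 12 ethyl vinyl ether
Product: 14 (5R)-5-[(1E,4S,5E)-6-bromo-4-(tert-butyldimethylsilyloxy)-2-methylhepta-1,5-dien-1-yl]-4-(1-ethoxyethenyl)-3-iodofuran-2(5H)-one, via open-chain (Z)-iodo hydroxy ester 13 (not isolated)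
Conditions: 12, t-BuLi, THF, −78 to 0 °C; CuI, −40 °C; 11 (2.2 equiv of cuprate, the first consumed by the hydroxyl), −78 °C; I2 (titrated to end point), −78 °C; warm to rt
Reagents that add atoms: iodine, II
Why: Conjugate syn-carbocupration of the ynoate by the lithium bis(1-ethoxyvinyl)cuprate (an acyl anion equivalent) places the two-carbon unit on C7 and copper on C11 cis to it, and iodinolysis with retention gives the (Z)-iodo enoate whose C6 alkoxide lies cis to the ester and lactonises to ring B; C6 is not touched.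

Step 9
Reactants: 14 enol ether
Product: 15 (5R)-4-(bromoacetyl)-5-[(1E,4S,5E)-6-bromo-4-(tert-butyldimethylsilyloxy)-2-methylhepta-1,5-dien-1-yl]-3-iodofuran-2(5H)-one
Conditions: NBS, NaHCO3, THF/H2O, 0 °C
Reagents that add atoms: N-bromosuccinimide, BrN1C(=O)CCC1=O; water, O
Why: Bromination of the enol ether in water (halogenation–hydrolysis) gives the bromomethyl ketone (C8 ketone, C9 bromide); the enol ether is far more nucleophilic than the trisubstituted alkenes.

Step 10
Reactants: 15 bromomethyl ketone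
Product: 16 (5R)-4-[(1R)-2-bromo-1-hydroxyethyl]-5-[(1E,4S,5E)-6-bromo-4-(tert-butyldimethylsilyloxy)-2-methylhepta-1,5-dien-1-yl]-3-iodofuran-2(5H)-one
Conditions: (R)-Me-CBS oxazaborolidine (20 mol%), catecholborane, toluene, −78 °C
Reagents that add atoms: none
Why: CBS reduction in which the butenolide carbon C7 acts as the large and CH2Br as the small ketone substituent, so that the (R)-oxazaborolidine delivers hydride to the face that gives the C8 configuration of the target (1R in this compound), with catalyst control overriding C6.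

Step 11
Reactants: 16 bromohydrin; 17 (tributylstannyl)methanol
Product: 18 (5R)-4-[(1R)-2-bromo-1-hydroxyethyl]-5-[(1E,4S,5E)-6-bromo-4-(tert-butyldimethylsilyloxy)-2-methylhepta-1,5-dien-1-yl]-3-(hydroxymethyl)furan-2(5H)-one
Conditions: Pd(PPh3)4 (10 mol%), CuI (20 mol%), 1,4-dioxane, 80 °C
Reagents that add atoms: none
Why: Stille coupling with transfer of the hydroxymethyl group installs C13; zerovalent palladium should insert into the activated α-iodo enoate C–I bond well before the unactivated alkenyl and alkyl bromides.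

Step 12
Reactants: 18 bromohydrin diol
Product: 20 (4S,6E,8S,10E,11aR)-8-(tert-butyldimethylsilyloxy)-4-hydroxy-3-(hydroxymethyl)-6,10-dimethyl-4,5,8,9-tetrahydrocyclodeca[b]furan-2(11aH)-one, via iodohydrin 19 (not isolated)
Conditions: NaI (1.5 equiv), DMA, 40 °C; then syringe-pump addition to NiBr2(dme) (30 mol%), 4,4′-di-tert-butyl-2,2′-bipyridine (30 mol%), Mn powder (3 equiv), DMA, 40 °C, final 1 mM
Reagents that add atoms: sodium iodide, [Na+].[I-] (its iodine appears only in 19)
Why: Proposed new method: the closest known reaction type is the nickel-catalysed reductive cross-electrophile coupling of alkenyl bromides with primary alkyl halides, including epoxide-derived halohydrins that give homoallylic alcohols, here asked to work within one molecule; zerovalent nickel inserts into the C10–Br bond with retention of the (E) geometry, the iodide 19 (from Finkelstein exchange) gives the C9 radical by halogen-atom transfer to monovalent nickel, and radical capture followed by reductive elimination from trivalent nickel forms C9–C10. Ring A (ten-membered) is closed head-to-tail between the primary sp3 carbon C9 and the alkenyl terminus C10, so there is no exo/endo alternative and ring B is only a spectator. No stereocentre is created: C8 keeps its C–O bond from step 10, C6 is not epimerised under the neutral, base-free conditions, and the C1=C10 geometry is that of the alkenyl bromide. The step needs cross- over homo-coupling (the sp2 and sp3 halides are activated at different nickel oxidation levels), cyclisation over oligomerisation (slow addition to 1 mM; two (E)-alkenes and the planar butenolide leave few rotors in the chain), and capture of the β-hydroxyalkyl radical faster than its reduction or its 5-exo addition to C4=C5 (high nickel loading; manganese instead of zinc to avoid reductive β-elimination of the halohydrin).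

Step 13
Reactants: 20 macrocyclic diol
Product: 21 [(4S,6E,8S,10E,11aR)-8-(tert-butyldimethylsilyloxy)-4-hydroxy-6,10-dimethyl-2-oxo-2,4,5,8,9,11a-hexahydrocyclodeca[b]furan-3-yl]methyl acetate
Conditions: Ac2O (1.1 equiv), 2,4,6-collidine, CH2Cl2, −20 °C
Reagents that add atoms: acetic anhydride, CC(=O)OC(C)=O
Why: Selective acylation of the primary allylic C13 hydroxyl over the hindered secondary C8 hydroxyl with a weak, bulky base that should not deprotonate C6.

Step 14
Reactants: 21 C13 acetate
Product: 22 (4S,6E,8S,10E,11aR)-3-(acetoxymethyl)-8-(tert-butyldimethylsilyloxy)-6,10-dimethyl-2-oxo-2,4,5,8,9,11a-hexahydrocyclodeca[b]furan-4-yl 2-methylprop-2-enoate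
Conditions: methacrylic anhydride, Et3N, DMAP (cat.), CH2Cl2, 0 °C
Reagents that add atoms: methacrylic anhydride, C=C(C)C(=O)OC(=O)C(C)=C
Why: DMAP-catalysed esterification of the C8 hydroxyl takes place at oxygen, so the C8 configuration is retained.

Step 15
Reactants: 22 silyl ether
Product: 23 (4S,6E,8S,10E,11aR)-3-(acetoxymethyl)-8-hydroxy-6,10-dimethyl-2-oxo-2,4,5,8,9,11a-hexahydrocyclodeca[b]furan-4-yl 2-methylprop-2-enoate
Conditions: HF·pyridine, pyridine, THF, 0 °C to rt
Reagents that add atoms: none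
Why: Fluoride-mediated desilylation under buffered conditions frees the C2 hydroxyl while both esters and the lactone survive.

Step 16
Reactants: 23 allylic alcohol
Product: 24 [(4S,6E,10E,11aR)-3-(acetoxymethyl)-6,10-dimethyl-2,8-dioxo-2,4,5,8,9,11a-hexahydrocyclodeca[b]furan-4-yl] 2-methylprop-2-enoate (CNP0325594.1)
Conditions: Dess–Martin periodinane, NaHCO3, CH2Cl2, 0 °C
Reagents that add atoms: none
Why: Dess–Martin oxidation of the secondary allylic alcohol gives the C2 enone under buffered, non-enolising conditions, so the C4=C5 alkene should stay out of conjugation and C6 and C8 are untouched.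

Compound list
1 | methyl 3-methylbut-2-enoate | COC(=O)C=C(C)C | starting material
2 | tert-butyl{[(1Z)-1-methoxy-3-methylbuta-1,3-dien-1-yl]oxy}dimethylsilane | CO/C(O[Si](C)(C)C(C)(C)C)=C/C(C)=C | intermediate
3 | but-2-ynal | CC#CC=O | starting material
4 | methyl (2E,5S)-5-hydroxy-3-methyloct-2-en-6-ynoate | COC(=O)/C=C(\C)C[C@H](O)C#CC | intermediate
5 | methyl (2E,5S)-5-(tert-butyldimethylsilyloxy)-3-methyloct-2-en-6-ynoate | COC(=O)/C=C(\C)C[C@H](O[Si](C)(C)C(C)(C)C)C#CC | intermediate
6 | alkenylzirconocene chloride from 5, zirconium on the methyl-bearing carbon, (E) | COC(=O)/C=C(\C)C[C@H](O[Si](C)(C)C(C)(C)C)/C=C(\C)[Zr](Cl)(C1C=CC=C1)C1C=CC=C1 | intermediate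
7 | methyl (2E,5S,6E)-7-bromo-5-(tert-butyldimethylsilyloxy)-3-methylocta-2,6-dienoate | COC(=O)/C=C(\C)C[C@H](O[Si](C)(C)C(C)(C)C)/C=C(\C)Br | intermediate
8 | (2E,5S,6E)-7-bromo-5-(tert-butyldimethylsilyloxy)-3-methylocta-2,6-dien-1-ol | OC/C=C(\C)C[C@H](O[Si](C)(C)C(C)(C)C)/C=C(\C)Br | intermediate
9 | (2E,5S,6E)-7-bromo-5-(tert-butyldimethylsilyloxy)-3-methylocta-2,6-dienal | O=C/C=C(\C)C[C@H](O[Si](C)(C)C(C)(C)C)/C=C(\C)Br | intermediate
10 | methyl propiolate | C#CC(=O)OC | starting material
11 | methyl (4R,5E,8S,9E)-10-bromo-8-(tert-butyldimethylsilyloxy)-4-hydroxy-6-methylundeca-5,9-dien-2-ynoate | COC(=O)C#C[C@H](O)/C=C(\C)C[C@H](O[Si](C)(C)C(C)(C)C)/C=C(\C)Br | intermediate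
12 | ethyl vinyl ether | C=COCC | starting material
13 | methyl (2Z,4R,5E,8S,9E)-10-bromo-8-(tert-butyldimethylsilyloxy)-3-(1-ethoxyethenyl)-4-hydroxy-2-iodo-6-methylundeca-2,5,9-trienoate | COC(=O)/C(I)=C(/C(=C)OCC)[C@H](O)/C=C(\C)C[C@H](O[Si](C)(C)C(C)(C)C)/C=C(\C)Br | intermediate
14 | (5R)-5-[(1E,4S,5E)-6-bromo-4-(tert-butyldimethylsilyloxy)-2-methylhepta-1,5-dien-1-yl]-4-(1-ethoxyethenyl)-3-iodofuran-2(5H)-one | CCOC(=C)C1=C(I)C(=O)O[C@@H]1/C=C(\C)C[C@H](O[Si](C)(C)C(C)(C)C)/C=C(\C)Br | intermediate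
15 | (5R)-4-(bromoacetyl)-5-[(1E,4S,5E)-6-bromo-4-(tert-butyldimethylsilyloxy)-2-methylhepta-1,5-dien-1-yl]-3-iodofuran-2(5H)-one | BrCC(=O)C1=C(I)C(=O)O[C@@H]1/C=C(\C)C[C@H](O[Si](C)(C)C(C)(C)C)/C=C(\C)Br | intermediate
16 | (5R)-4-[(1R)-2-bromo-1-hydroxyethyl]-5-[(1E,4S,5E)-6-bromo-4-(tert-butyldimethylsilyloxy)-2-methylhepta-1,5-dien-1-yl]-3-iodofuran-2(5H)-one | BrC[C@H](O)C1=C(I)C(=O)O[C@@H]1/C=C(\C)C[C@H](O[Si](C)(C)C(C)(C)C)/C=C(\C)Br | intermediate
17 | (tributylstannyl)methanol | CCCC[Sn](CCCC)(CCCC)CO | starting material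
18 | (5R)-4-[(1R)-2-bromo-1-hydroxyethyl]-5-[(1E,4S,5E)-6-bromo-4-(tert-butyldimethylsilyloxy)-2-methylhepta-1,5-dien-1-yl]-3-(hydroxymethyl)furan-2(5H)-one | BrC[C@H](O)C1=C(CO)C(=O)O[C@@H]1/C=C(\C)C[C@H](O[Si](C)(C)C(C)(C)C)/C=C(\C)Br | intermediate
19 | (5R)-5-[(1E,4S,5E)-6-bromo-4-(tert-butyldimethylsilyloxy)-2-methylhepta-1,5-dien-1-yl]-3-(hydroxymethyl)-4-[(1R)-1-hydroxy-2-iodoethyl]furan-2(5H)-one | IC[C@H](O)C1=C(CO)C(=O)O[C@@H]1/C=C(\C)C[C@H](O[Si](C)(C)C(C)(C)C)/C=C(\C)Br | intermediate
20 | (4S,6E,8S,10E,11aR)-8-(tert-butyldimethylsilyloxy)-4-hydroxy-3-(hydroxymethyl)-6,10-dimethyl-4,5,8,9-tetrahydrocyclodeca[b]furan-2(11aH)-one | O[C@H]1C/C(C)=C/[C@@H](O[Si](C)(C)C(C)(C)C)C/C(C)=C/[C@H]2OC(=O)C(CO)=C12 | intermediate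
21 | [(4S,6E,8S,10E,11aR)-8-(tert-butyldimethylsilyloxy)-4-hydroxy-6,10-dimethyl-2-oxo-2,4,5,8,9,11a-hexahydrocyclodeca[b]furan-3-yl]methyl acetate | O[C@H]1C/C(C)=C/[C@@H](O[Si](C)(C)C(C)(C)C)C/C(C)=C/[C@H]2OC(=O)C(COC(C)=O)=C12 | intermediate
22 | (4S,6E,8S,10E,11aR)-3-(acetoxymethyl)-8-(tert-butyldimethylsilyloxy)-6,10-dimethyl-2-oxo-2,4,5,8,9,11a-hexahydrocyclodeca[b]furan-4-yl 2-methylprop-2-enoate | C=C(C)C(=O)O[C@H]1C/C(C)=C/[C@@H](O[Si](C)(C)C(C)(C)C)C/C(C)=C/[C@H]2OC(=O)C(COC(C)=O)=C12 | intermediate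
23 | (4S,6E,8S,10E,11aR)-3-(acetoxymethyl)-8-hydroxy-6,10-dimethyl-2-oxo-2,4,5,8,9,11a-hexahydrocyclodeca[b]furan-4-yl 2-methylprop-2-enoate | C=C(C)C(=O)O[C@H]1C/C(C)=C/[C@@H](O)C/C(C)=C/[C@H]2OC(=O)C(COC(C)=O)=C12 | intermediate
24 | [(4S,6E,10E,11aR)-3-(acetoxymethyl)-6,10-dimethyl-2,8-dioxo-2,4,5,8,9,11a-hexahydrocyclodeca[b]furan-4-yl] 2-methylprop-2-enoate (CNP0325594.1) | C=C(C)C(=O)O[C@H]1C/C(C)=C/C(=O)C/C(C)=C/[C@H]2OC(=O)C(COC(C)=O)=C12 | target

Total step count: 16. Longest linear sequence: 16 steps (1 to 24; the route is linear, with 3, 10, 12 and 17 entering as purchased partners).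

Steps most likely to fail

Step 12 (Proposed new method). Oligomerisation through intermolecular radical capture, reduction of the C9 radical or its 5-exo addition to C4=C5, and reductive β-elimination of the halohydrin may all outrun ring closure. The fallback uses a two-electron manifold of known type, an intramolecular Negishi coupling. It sets out from 18: both hydroxyls are silylated (TESOTf, 2,6-lutidine, CH2Cl2, −78 °C) to the bis(triethylsilyl) ether F1, and the bromide is exchanged (NaI, acetone) to the iodide F2. Activated zinc dust with LiCl in THF at 0 °C inserts into the C9–I bond to give the alkylzinc iodide F3. This is added slowly to Pd2(dba)3 and tri(2-furyl)phosphine in THF/DMA, where it couples with the alkenyl bromide and closes ring A as the bis(triethylsilyl) macrocycle F4. PPTS in MeOH then removes both triethylsilyl ethers while the secondary TBS ether stays, and the route is rejoined at 20.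

Step 8. Iodine may attack the electron-rich enol ether, the enol ether may hydrolyse on work-up, or the 1-ethoxyvinyl group may transfer incompletely. The fallback carries the two-carbon unit as a vinyl group and sets C8 by diboration instead of ketone reduction. It sets out from 11: the magnesium divinylcuprate from vinylmagnesium bromide and CuI, then I2, gives the 3-iodo-4-vinylbutenolide F5. Stille hydroxymethylation with 17 gives the alcohol F6, and TBSCl/imidazole gives the silyl ether F7. Platinum-catalysed enantioselective diboration of the terminal vinyl group (Pt(dba)3, TADDOL-derived phosphonite, B2pin2, THF, 60 °C) gives the bis(boronate) F8, which is oxidised without isolation (NaBO3, THF/H2O) to the diol F9. Appel bromination of the primary hydroxyl (CBr4, PPh3, 0 °C) gives the bromohydrin F10. PPTS in MeOH removes the primary silyl ether and the route is rejoined at 18.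

Step 7. Facial selectivity or conversion may be poor in the alkynylation of this β,β-disubstituted enal. The fallback sets C6 by reduction instead of addition. It sets out from 9: the lithium acetylide of 10 (LiHMDS, THF, −78 °C) adds to give the carbinol as a mixture of C4 epimers F11, and Dess–Martin oxidation gives the ynone F12. Noyori transfer hydrogenation of the alkynyl ketone (RuCl(p-cymene)(TsDPEN) of the configuration that gives 4R, HCO2H/Et3N) rejoins the route at 11.

Further compounds
F1 | step 12 | (5R)-4-[(1R)-2-bromo-1-(triethylsilyloxy)ethyl]-5-[(1E,4S,5E)-6-bromo-4-(tert-butyldimethylsilyloxy)-2-methylhepta-1,5-dien-1-yl]-3-[(triethylsilyloxy)methyl]furan-2(5H)-one | BrC[C@H](O[Si](CC)(CC)CC)C1=C(CO[Si](CC)(CC)CC)C(=O)O[C@@H]1/C=C(\C)C[C@H](O[Si](C)(C)C(C)(C)C)/C=C(\C)Br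
F2 | step 12 | (5R)-5-[(1E,4S,5E)-6-bromo-4-(tert-butyldimethylsilyloxy)-2-methylhepta-1,5-dien-1-yl]-4-[(1R)-2-iodo-1-(triethylsilyloxy)ethyl]-3-[(triethylsilyloxy)methyl]furan-2(5H)-one | IC[C@H](O[Si](CC)(CC)CC)C1=C(CO[Si](CC)(CC)CC)C(=O)O[C@@H]1/C=C(\C)C[C@H](O[Si](C)(C)C(C)(C)C)/C=C(\C)Br
F3 | step 12 | alkylzinc iodide from F2 (zinc on C9) | I[Zn]C[C@H](O[Si](CC)(CC)CC)C1=C(CO[Si](CC)(CC)CC)C(=O)O[C@@H]1/C=C(\C)C[C@H](O[Si](C)(C)C(C)(C)C)/C=C(\C)Br
F4 | step 12 | (4S,6E,8S,10E,11aR)-8-(tert-butyldimethylsilyloxy)-6,10-dimethyl-4-(triethylsilyloxy)-3-[(triethylsilyloxy)methyl]-4,5,8,9-tetrahydrocyclodeca[b]furan-2(11aH)-one | CC[Si](CC)(CC)O[C@H]1C/C(C)=C/[C@@H](O[Si](C)(C)C(C)(C)C)C/C(C)=C/[C@H]2OC(=O)C(CO[Si](CC)(CC)CC)=C12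
F5 | step 8 | (5R)-5-[(1E,4S,5E)-6-bromo-4-(tert-butyldimethylsilyloxy)-2-methylhepta-1,5-dien-1-yl]-4-ethenyl-3-iodofuran-2(5H)-one | C=CC1=C(I)C(=O)O[C@@H]1/C=C(\C)C[C@H](O[Si](C)(C)C(C)(C)C)/C=C(\C)Br
F6 | step 8 | (5R)-5-[(1E,4S,5E)-6-bromo-4-(tert-butyldimethylsilyloxy)-2-methylhepta-1,5-dien-1-yl]-4-ethenyl-3-(hydroxymethyl)furan-2(5H)-one | C=CC1=C(CO)C(=O)O[C@@H]1/C=C(\C)C[C@H](O[Si](C)(C)C(C)(C)C)/C=C(\C)Br
F7 | step 8 | (5R)-5-[(1E,4S,5E)-6-bromo-4-(tert-butyldimethylsilyloxy)-2-methylhepta-1,5-dien-1-yl]-3-[(tert-butyldimethylsilyloxy)methyl]-4-ethenylfuran-2(5H)-one | C=CC1=C(CO[Si](C)(C)C(C)(C)C)C(=O)O[C@@H]1/C=C(\C)C[C@H](O[Si](C)(C)C(C)(C)C)/C=C(\C)Br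
F8 | step 8 | 1,2-bis(pinacol boronate) from F7 (boron on C8 and C9, C8 configured as in 20) | CC1(C)OB(OC1(C)C)C[C@H](B1OC(C)(C)C(C)(C)O1)C1=C(CO[Si](C)(C)C(C)(C)C)C(=O)O[C@@H]1/C=C(\C)C[C@H](O[Si](C)(C)C(C)(C)C)/C=C(\C)Br
F9 | step 8 | (5R)-5-[(1E,4S,5E)-6-bromo-4-(tert-butyldimethylsilyloxy)-2-methylhepta-1,5-dien-1-yl]-3-[(tert-butyldimethylsilyloxy)methyl]-4-[(1R)-1,2-dihydroxyethyl]furan-2(5H)-one | OC[C@H](O)C1=C(CO[Si](C)(C)C(C)(C)C)C(=O)O[C@@H]1/C=C(\C)C[C@H](O[Si](C)(C)C(C)(C)C)/C=C(\C)Br
F10 | step 8 | (5R)-4-[(1R)-2-bromo-1-hydroxyethyl]-5-[(1E,4S,5E)-6-bromo-4-(tert-butyldimethylsilyloxy)-2-methylhepta-1,5-dien-1-yl]-3-[(tert-butyldimethylsilyloxy)methyl]furan-2(5H)-one | BrC[C@H](O)C1=C(CO[Si](C)(C)C(C)(C)C)C(=O)O[C@@H]1/C=C(\C)C[C@H](O[Si](C)(C)C(C)(C)C)/C=C(\C)Br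
F11 | step 7 | methyl (5E,8S,9E)-10-bromo-8-(tert-butyldimethylsilyloxy)-4-hydroxy-6-methylundeca-5,9-dien-2-ynoate, mixture of C4 epimers | COC(=O)C#CC(O)/C=C(\C)C[C@H](O[Si](C)(C)C(C)(C)C)/C=C(\C)Br
F12 | step 7 | methyl (5E,8S,9E)-10-bromo-8-(tert-butyldimethylsilyloxy)-6-methyl-4-oxoundeca-5,9-dien-2-ynoate | COC(=O)C#CC(=O)/C=C(\C)C[C@H](O[Si](C)(C)C(C)(C)C)/C=C(\C)Br
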